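**Retrosynthetic overview**
1. Ring atoms are lettered a–f: a = CH carrying the 3-acyloxypropyl chain, b = alkylidene carbon, c and d = the two ring CH2, e = C(CH3)(OH), f = quaternary C(CH3). The linoleate is put on last by acylation of the primary alcohol; the side chain comes from hydroboration/B-alkyl Suzuki–Miyaura coupling of a vinyl group on f with vinyl iodide 30.
2. Carbinol e and the enal go back to the 4-alkylidenecyclohexanone ester 17 (ketone → methylidene → spiro-epoxide → hydride; ester → allylic alcohol → enal).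
3. Key disconnection: ring bond b–c. The enabling feature is that alkylidene carbon b and carbinol carbon e are 1,4-related in the cyclohexane through the CH2–CH2 unit c–d. With e as a ketone, c is its homoenolate carbon, so the ring closes by palladium-catalysed ring-opening cross-coupling of a siloxycyclopropane (temporary ring holding c, d, e) with a stereodefined enol triflate at b.
4. Stereocentres a (tertiary) and f (quaternary) are set together by an enantioselective Ireland–Claisen rearrangement of (E)-allyl ester 9; the cyclopropanol comes from a Kulinkovich reaction.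
5. Order of ring formation: cyclopropane (step 2, temporary), cyclohexane (step 10), spiro-oxirane (step 12, temporary).

Key step: step 10

Remark: the sense of asymmetric induction of the diazaborolidine controller in step 7 is assigned by analogy with simpler (E)-allyl esters; should it prove opposite for ester 9, the (R,R)-controller is used without other change.

Step 1
Reactants: 1 glycolaldehyde dimer; 2 ethyl 2-(triphenylphosphoranylidene)propanoate
Product: 3 ethyl (2E)-4-hydroxy-2-methylbut-2-enoate
Conditions: CH2Cl2, reflux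
Reagents that add atoms: none
Why: Wittig olefination of the aldehyde released from the dimer with the stabilised ylide should give the (E)-enoate (ester trans to CH2OH).

Step 2
Reactants: 3 ethyl (2E)-4-hydroxy-2-methylbut-2-enoate
Product: 4 1-[(2E)-4-hydroxybut-2-en-2-yl]cyclopropan-1-ol
Conditions: EtMgBr (4.5 equiv, slow addition), Ti(OiPr)4 (0.3 equiv), THF, 0 °C to rt; aq. NH4Cl
Reagents that add atoms: ethylmagnesium bromide, CC[Mg]Br
Why: Kulinkovich cyclopropanation (titanacyclopropane from EtMgBr and Ti(OiPr)4) turns the ester into the 1-alkenylcyclopropanol, as known for alpha-substituted alpha,beta-unsaturated esters; the alkene geometry is not touched and the free hydroxyl only consumes Grignard reagent.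

Step 3
Reactants: 5 pentane-1,5-diol
Product: 6 5-hydroxypentyl 2,2-dimethylpropanoate
Conditions: 5 (3 equiv), pivaloyl chloride (1 equiv), pyridine, CH2Cl2, 0 °C
Reagents that add atoms: pivaloyl chloride, CC(C)(C)C(Cl)=O
Why: Statistical mono-acylation of the symmetrical diol used in excess; the pivalate has no alpha-hydrogen and so cannot compete in the later enolisation.

Step 4
Reactants: 6 5-hydroxypentyl 2,2-dimethylpropanoate
Product: 7 5-[(2,2-dimethylpropanoyl)oxy]pentanoic acid
Conditions: TEMPO (cat.), PhI(OAc)2 (2.2 equiv), MeCN–H2O, rt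
Reagents that add atoms: water, O
Why: Oxoammonium (TEMPO) oxidation of the primary alcohol through the aldehyde hydrate to the acid; the pivalate is inert.

Step 5
Reactants: 4 1-[(2E)-4-hydroxybut-2-en-2-yl]cyclopropan-1-ol; 7 5-[(2,2-dimethylpropanoyl)oxy]pentanoic acid
Product: 8 (2E)-3-(1-hydroxycyclopropyl)but-2-en-1-yl 5-[(2,2-dimethylpropanoyl)oxy]pentanoate
Conditions: EDC·HCl, DMAP (cat.), CH2Cl2, 0 °C
Reagents that add atoms: none
Why: Steglich-type carbodiimide esterification; the primary allylic hydroxyl is acylated while the tertiary cyclopropanol stays free.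

Step 6
Reactants: 8 (2E)-3-(1-hydroxycyclopropyl)but-2-en-1-yl 5-[(2,2-dimethylpropanoyl)oxy]pentanoate
Product: 9 (2E)-3-{1-[(triethylsilyl)oxy]cyclopropyl}but-2-en-1-yl 5-[(2,2-dimethylpropanoyl)oxy]pentanoate
Conditions: Et3SiCl, imidazole, DMAP (cat.), CH2Cl2, rt
Reagents that add atoms: chlorotriethylsilane, CC[Si](Cl)(CC)CC
Why: Silylation shields the cyclopropanol from the boron reagent and from triflation, and the siloxycyclopropane is the latent homoenolate of the key step.

Step 7
Reactants: 9 (2E)-3-{1-[(triethylsilyl)oxy]cyclopropyl}but-2-en-1-yl 5-[(2,2-dimethylpropanoyl)oxy]pentanoate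
Product: 11 (2R,3R)-2-{3-[(2,2-dimethylpropanoyl)oxy]propyl}-3-methyl-3-{1-[(triethylsilyl)oxy]cyclopropyl}pent-4-enoic acid, via boron ketene acetal 10 (not isolated)
Conditions: (4S,5S)-2-bromo-4,5-diphenyl-1,3-bis{[3,5-bis(trifluoromethyl)phenyl]sulfonyl}-1,3,2-diazaborolidine (1.2 equiv, preformed), Et3N, toluene–hexane, −78 °C, then 4 °C to rt; aqueous work-up
Reagents that add atoms: none
Why: Ireland–Claisen rearrangement of a chiral boron ketene acetal: soft enolisation gives the E(O) ketene acetal (side chain cis to the allyloxy group), the chair transition state with the (E)-allyl unit (siloxycyclopropyl pseudo-equatorial) sets tertiary centre a and quaternary centre f in the required relative configuration, and the C2-symmetric diazaborolidine chooses the enantiotopic face.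

Step 8
Reactants: 11 the (2R,3R)-acid; 12 methyl propanoate
Product: 14 methyl (4R,5R)-2,5-dimethyl-3-oxo-4-{3-[(2,2-dimethylpropanoyl)oxy]propyl}-5-{1-[(triethylsilyl)oxy]cyclopropyl}hept-6-enoate (both C2 epimers), via acyl imidazolide 13 (not isolated)
Conditions: carbonyldiimidazole, THF, rt; then LiCH(CH3)CO2Me (from 12 and LiN(iPr)2, 2.5 equiv), THF, −78 °C; AcOH quench
Reagents that add atoms: none
Why: Crossed Claisen condensation (C-acylation of the ester enolate by the acyl imidazolide); the beta-keto ester is held as its enolate, so centre a should not epimerise, and the new C2 centre does not matter because it becomes sp2 in step 9.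

Step 9
Reactants: 14 the beta-keto ester
Product: 15 methyl (2E,4R,5R)-2,5-dimethyl-4-{3-[(2,2-dimethylpropanoyl)oxy]propyl}-5-{1-[(triethylsilyl)oxy]cyclopropyl}-3-{[(trifluoromethyl)sulfonyl]oxy}hepta-2,6-dienoate
Conditions: Tf2O, aq. Me4NOH, hexane–toluene, 0 °C
Reagents that add atoms: trifluoromethanesulfonic anhydride, O=S(=O)(OS(=O)(=O)C(F)(F)F)C(F)(F)F
Why: O-Triflation of the non-chelated tetramethylammonium enolate, a protocol that favours the (E)-enol triflate of beta-keto esters (OTf trans to the ester), which is the geometry the ring closure must transfer.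

Step 10
Reactants: 15 the (E)-enol triflate
Product: 17 methyl (2Z)-2-[(2S,3R)-3-ethenyl-3-methyl-4-oxo-2-{3-[(2,2-dimethylpropanoyl)oxy]propyl}cyclohexylidene]propanoate, via free cyclopropanol 16 (not isolated)
Conditions: CsF (3 equiv), Pd(OAc)2 (10 mol%), XPhos (20 mol%), toluene–THF, 65 °C
Reagents that add atoms: none
Why: Fluoride unmasks the cyclopropanolate 16; oxidative addition of zerovalent palladium into the C–OTf bond gives a divalent alkenylpalladium that binds the alkoxide, strain-driven beta-carbon elimination opens the three-membered ring to a palladium homoenolate (Pd–CH2CH2–C=O), and C(sp2)–C(sp3) reductive elimination forms the bond between alkylidene carbon b and ring CH2 c. The closest known reaction type is the palladium-catalysed ring-opening cross-coupling of cyclopropanols and siloxycyclopropanes (ketone homoenolates) with aryl and alkenyl halides or triflates, here run intramolecularly. The six-membered carbocycle closes by reductive elimination from a seven-membered palladacycle, the alkene staying exocyclic (a 6-exo closure in the sense of the product). No stereocentre is formed: centres a and f from step 7 are not at an acidic or metalated position, and the tetrasubstituted alkene keeps the geometry of the (E)-triflate because both organometallic steps go with retention (the descriptor becomes Z only through the priority rules). The selectivity needed is cross-coupling over beta-hydride elimination of the homoenolate (enone plus reduced alkene) and over E/Z scrambling of the alkenylpalladium; the intramolecular six-ring setting and the bulky electron-rich biarylphosphine should secure it. The same operation consumes the temporary cyclopropane and leaves the ring ketone at e that later becomes the tertiary carbinol.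

Step 11
Reactants: 17 the ring ketone
Product: 18 methyl (2Z)-2-[(2S,3R)-3-ethenyl-3-methyl-4-methylidene-2-{3-[(2,2-dimethylpropanoyl)oxy]propyl}cyclohexylidene]propanoate
Conditions: Ph3PCH3Br, KN(SiMe3)2, toluene, 0 °C to 80 °C
Reagents that add atoms: methyltriphenylphosphonium bromide, C[P+](c1ccccc1)(c1ccccc1)c1ccccc1.[Br-]
Why: Wittig methylenation; the non-stabilised ylide attacks only the ketone (both esters untouched) and salt-free conditions limit enolisation next to the alkylidene unit.

Step 12
Reactants: 18 the methylidene compound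
Product: 19 spiro-epoxide of 18 at carbon e (oxirane oxygen on the ring face of the vinyl group and trans to the side chain on a)
Conditions: mCPBA, NaHCO3, CH2Cl2, 0 °C
Reagents that add atoms: 3-chloroperbenzoic acid, OOC(=O)c1cccc(Cl)c1
Why: Prilezhaev epoxidation: the 1,1-disubstituted exocyclic alkene is far more nucleophilic than the neopentyl vinyl group and the electron-poor enoate; with the side chain on a held axial by allylic 1,3-strain, the peracid should approach from the opposite ring face (that of the vinyl group), which sets centre e by substrate control.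

Step 13
Reactants: 19 the spiro-epoxide
Product: 20 (2Z)-2-[(2S,3R,4S)-3-ethenyl-4-hydroxy-2-(3-hydroxypropyl)-3,4-dimethylcyclohexylidene]propan-1-ol
Conditions: LiAlH4 (excess), THF, 0 °C to rt; aq. potassium sodium tartrate
Reagents that add atoms: none
Why: Hydride opens the spiro-epoxide at its CH2 terminus (SN2), so the oxygen keeps its configuration at e and the new methyl is cis to the methyl on f; the same reagent reduces the enoate to the allylic alcohol (1,2-reduction) and cleaves the pivalate.

Step 14
Reactants: 21 prop-2-yn-1-ol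
Product: 23 (2E)-3-iodo-2-methylprop-2-en-1-ol, via alkenylalane 22 (not isolated)
Conditions: AlMe3 (3 equiv), Cp2ZrCl2 (0.25 equiv), CH2Cl2, 0 °C to rt; then I2, THF, −30 °C
Reagents that add atoms: trimethylaluminium, C[Al](C)C; iodine, II
Why: Zirconium-catalysed carboalumination adds methyl and aluminium syn across the alkyne (methyl on the internal carbon), and iodinolysis with retention gives the (E)-vinyl iodide.

Step 15
Reactants: 23 (2E)-3-iodo-2-methylprop-2-en-1-ol
Product: 24 (2E)-3-iodo-2-methylprop-2-enal
Conditions: MnO2, CH2Cl2, rt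
Reagents that add atoms: none
Why: Selective oxidation of an allylic alcohol by MnO2 without isomerisation of the alkene.

Step 16
Reactants: 24 (2E)-3-iodo-2-methylprop-2-enal; 25 geranyl chloride
Product: 27 racemic (1E,5E)-1-iodo-2,6,10-trimethylundeca-1,5,9-trien-3-ol, via geranylbarium chloride 26 (not isolated)
Conditions: 25, activated barium (from BaI2 and lithium biphenylide), THF, −78 °C; then 24, −78 °C
Reagents that add atoms: none
Why: Allylbarium addition to an aldehyde is alpha-selective (bond formation through the CH2 terminus) and retains the (E)-geometry of the allyl unit, giving the linear homoallylic alcohol as a racemate.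

Step 17
Reactants: 27 the racemic alcohol
Product: 28 (1E,5E)-1-iodo-2,6,10-trimethylundeca-1,5,9-trien-3-one
Conditions: Dess–Martin periodinane, NaHCO3, CH2Cl2, 0 °C
Reagents that add atoms: none
Why: Buffered Dess–Martin oxidation gives the enone under neutral conditions that should not move the beta,gamma-double bond into conjugation.

Step 18
Reactants: 28 the enone
Product: 29 (3R,1E,5E)-1-iodo-2,6,10-trimethylundeca-1,5,9-trien-3-ol
Conditions: (S)-2-methyl-CBS-oxazaborolidine (0.2 equiv), catecholborane, toluene, −78 °C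
Reagents that add atoms: none
Why: Corey–Bakshi–Shibata reduction in which the alpha-methyl alkenyl group acts as the large substituent, so the (S)-catalyst should deliver the (R)-carbinol; catecholborane at low temperature avoids hydroboration of the alkenes.

Step 19
Reactants: 29 the (R)-alcohol
Product: 30 tert-butyl{[(3R,1E,5E)-1-iodo-2,6,10-trimethylundeca-1,5,9-trien-3-yl]oxy}dimethylsilane
Conditions: TBSCl, imidazole, DMF, rt
Reagents that add atoms: tert-butylchlorodimethylsilane, CC(C)(C)[Si](C)(C)Cl
Why: Standard silylation of the secondary allylic alcohol; the ether survives the coupling, oxidation and acylation steps.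

Step 20
Reactants: 20 the triol; 30 the vinyl iodide
Product: 32 (2Z)-2-[(2S,3R,4S)-4-hydroxy-2-(3-hydroxypropyl)-3,4-dimethyl-3-{(3E,5R,7E)-5-[(tert-butyldimethylsilyl)oxy]-4,8,12-trimethyltrideca-3,7,11-trien-1-yl}cyclohexylidene]propan-1-ol, via B-alkyl-9-BBN 31 (not isolated)
Conditions: 9-BBN dimer (excess), THF, rt to 50 °C; then 30, Pd(dppf)Cl2, AsPh3, Cs2CO3, DMF–H2O, rt
Reagents that add atoms: none
Why: Hydroboration with 9-BBN is anti-Markovnikov and touches only the terminal vinyl group (the tetrasubstituted alkene is inert and the hydroxyls are masked as borinates by the excess reagent); the B-alkyl Suzuki–Miyaura coupling joins the primary alkylborane to the vinyl iodide with retention of the (E)-geometry.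

Step 21
Reactants: 32 the coupled triol
Product: 33 (2Z)-2-[(2S,3R,4S)-4-hydroxy-2-(3-hydroxypropyl)-3,4-dimethyl-3-{(3E,5R,7E)-5-[(tert-butyldimethylsilyl)oxy]-4,8,12-trimethyltrideca-3,7,11-trien-1-yl}cyclohexylidene]propanal
Conditions: MnO2, CH2Cl2, rt
Reagents that add atoms: none
Why: MnO2 oxidises only the allylic primary alcohol to the enal; the saturated primary and the tertiary alcohol stay, and the alkene geometry is kept under these neutral conditions.

Step 22
Reactants: 33 the hydroxy enal; 34 linoleic acid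
Product: 35 the 5-O-tert-butyldimethylsilyl ether of the target
Conditions: EDC·HCl, DMAP, CH2Cl2, 0 °C to rt
Reagents that add atoms: none
Why: Steglich-type esterification of the only primary alcohol; the tertiary alcohol is not acylated and the skipped diene of the acid is untouched.

Step 23
Reactants: 35 the silyl ether
Product: 36 3-[(1S,2R,3S,6Z)-3-hydroxy-2-{(3E,5R,7E)-5-hydroxy-4,8,12-trimethyltrideca-3,7,11-trien-1-yl}-2,3-dimethyl-6-(1-oxopropan-2-ylidene)cyclohexyl]propyl (9Z,12Z)-octadeca-9,12-dienoate
Conditions: HF·pyridine, pyridine, THF, 0 °C to rt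
Reagents that add atoms: none
Why: Buffered fluoride cleavage of the secondary silyl ether, mild enough for the enal, the ester and the allylic carbinol.

**Compound list**
1 | glycolaldehyde dimer (2,5-dihydroxy-1,4-dioxane) | OC1COC(O)CO1 | starting material
2 | ethyl 2-(triphenylphosphoranylidene)propanoate | CCOC(=O)C(C)=P(c1ccccc1)(c1ccccc1)c1ccccc1 | starting material
3 | ethyl (2E)-4-hydroxy-2-methylbut-2-enoate | CCOC(=O)/C(C)=C/CO | intermediate
4 | 1-[(2E)-4-hydroxybut-2-en-2-yl]cyclopropan-1-ol | OC/C=C(\C)C1(O)CC1 | intermediate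
5 | pentane-1,5-diol | OCCCCCO | starting material
6 | 5-hydroxypentyl 2,2-dimethylpropanoate | CC(C)(C)C(=O)OCCCCCO | intermediate
7 | 5-[(2,2-dimethylpropanoyl)oxy]pentanoic acid | CC(C)(C)C(=O)OCCCCC(=O)O | intermediate
8 | (2E)-3-(1-hydroxycyclopropyl)but-2-en-1-yl 5-[(2,2-dimethylpropanoyl)oxy]pentanoate | CC(C)(C)C(=O)OCCCCC(=O)OC/C=C(\C)C1(O)CC1 | intermediate
9 | (2E)-3-{1-[(triethylsilyl)oxy]cyclopropyl}but-2-en-1-yl 5-[(2,2-dimethylpropanoyl)oxy]pentanoate | CC(C)(C)C(=O)OCCCCC(=O)OC/C=C(\C)C1(O[Si](CC)(CC)CC)CC1 | intermediate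
10 | E(O) boron ketene acetal of 9 bound to the (4S,5S)-diazaborolidine (side chain cis to the allyloxy group) | CC(C)(C)C(=O)OCCC/C=C(\OC/C=C(\C)C1(O[Si](CC)(CC)CC)CC1)OB1N(S(=O)(=O)c2cc(cc(c2)C(F)(F)F)C(F)(F)F)[C@@H](c2ccccc2)[C@H](c2ccccc2)N1S(=O)(=O)c1cc(cc(c1)C(F)(F)F)C(F)(F)F | intermediate
11 | (2R,3R)-2-{3-[(2,2-dimethylpropanoyl)oxy]propyl}-3-methyl-3-{1-[(triethylsilyl)oxy]cyclopropyl}pent-4-enoic acid | CC(C)(C)C(=O)OCCC[C@@H](C(=O)O)[C@@](C)(C=C)C1(O[Si](CC)(CC)CC)CC1 | intermediate
12 | methyl propanoate | CCC(=O)OC | starting material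
13 | 1-acylimidazole of acid 11 | CC(C)(C)C(=O)OCCC[C@@H](C(=O)n1ccnc1)[C@@](C)(C=C)C1(O[Si](CC)(CC)CC)CC1 | intermediate
14 | methyl (4R,5R)-2,5-dimethyl-3-oxo-4-{3-[(2,2-dimethylpropanoyl)oxy]propyl}-5-{1-[(triethylsilyl)oxy]cyclopropyl}hept-6-enoate (both C2 epimers) | CC(C)(C)C(=O)OCCC[C@@H](C(=O)C(C)C(=O)OC)[C@@](C)(C=C)C1(O[Si](CC)(CC)CC)CC1 | intermediate
15 | methyl (2E,4R,5R)-2,5-dimethyl-4-{3-[(2,2-dimethylpropanoyl)oxy]propyl}-5-{1-[(triethylsilyl)oxy]cyclopropyl}-3-{[(trifluoromethyl)sulfonyl]oxy}hepta-2,6-dienoate | CC(C)(C)C(=O)OCCC[C@@H](/C(OS(=O)(=O)C(F)(F)F)=C(/C)C(=O)OC)[C@@](C)(C=C)C1(O[Si](CC)(CC)CC)CC1 | intermediate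
16 | free cyclopropanol of 15 (caesium alkoxide in the flask) | CC(C)(C)C(=O)OCCC[C@@H](/C(OS(=O)(=O)C(F)(F)F)=C(/C)C(=O)OC)[C@@](C)(C=C)C1(O)CC1 | intermediate
17 | methyl (2Z)-2-[(2S,3R)-3-ethenyl-3-methyl-4-oxo-2-{3-[(2,2-dimethylpropanoyl)oxy]propyl}cyclohexylidene]propanoate | CC(C)(C)C(=O)OCCC[C@H]1/C(=C(/C)C(=O)OC)CCC(=O)[C@]1(C)C=C | intermediate
18 | methyl (2Z)-2-[(2S,3R)-3-ethenyl-3-methyl-4-methylidene-2-{3-[(2,2-dimethylpropanoyl)oxy]propyl}cyclohexylidene]propanoate | CC(C)(C)C(=O)OCCC[C@H]1/C(=C(/C)C(=O)OC)CCC(=C)[C@]1(C)C=C | intermediate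
19 | spiro-epoxide of 18 at carbon e (1-oxaspiro[2.5]octane; oxirane oxygen cis to the vinyl group) | CC(C)(C)C(=O)OCCC[C@H]1/C(=C(/C)C(=O)OC)CC[C@]2(OC2)[C@]1(C)C=C | intermediate
20 | (2Z)-2-[(2S,3R,4S)-3-ethenyl-4-hydroxy-2-(3-hydroxypropyl)-3,4-dimethylcyclohexylidene]propan-1-ol | OCCC[C@H]1/C(=C(/C)CO)CC[C@](C)(O)[C@]1(C)C=C | intermediate
21 | prop-2-yn-1-ol | C#CCO | starting material
22 | (E)-alkenylalane from carboalumination (aluminium alkoxide) | C[Al](C)/C=C(\C)CO[Al](C)C | intermediate
23 | (2E)-3-iodo-2-methylprop-2-en-1-ol | OC/C(C)=C/I | intermediate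
24 | (2E)-3-iodo-2-methylprop-2-enal | O=C/C(C)=C/I | intermediate
25 | geranyl chloride ((2E)-1-chloro-3,7-dimethylocta-2,6-diene) | CC(C)=CCC/C(C)=C/CCl | starting material
26 | geranylbarium chloride | CC(C)=CCC/C(C)=C/C[Ba]Cl | intermediate
27 | racemic (1E,5E)-1-iodo-2,6,10-trimethylundeca-1,5,9-trien-3-ol | I/C=C(\C)C(O)C/C=C(\C)CCC=C(C)C | intermediate
28 | (1E,5E)-1-iodo-2,6,10-trimethylundeca-1,5,9-trien-3-one | I/C=C(\C)C(=O)C/C=C(\C)CCC=C(C)C | intermediate
29 | (3R,1E,5E)-1-iodo-2,6,10-trimethylundeca-1,5,9-trien-3-ol | I/C=C(\C)[C@H](O)C/C=C(\C)CCC=C(C)C | intermediate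
30 | tert-butyl{[(3R,1E,5E)-1-iodo-2,6,10-trimethylundeca-1,5,9-trien-3-yl]oxy}dimethylsilane | I/C=C(\C)[C@H](O[Si](C)(C)C(C)(C)C)C/C=C(\C)CCC=C(C)C | intermediate
31 | B-alkyl-9-BBN adduct of triol 20 | OCCC[C@H]1/C(=C(/C)CO)CC[C@](C)(O)[C@]1(C)CCB1C2CCCC1CCC2 | intermediate
32 | coupled triol silyl ether (name in step 20) | OCCC[C@H]1/C(=C(/C)CO)CC[C@](C)(O)[C@]1(C)CC/C=C(\C)[C@H](O[Si](C)(C)C(C)(C)C)C/C=C(\C)CCC=C(C)C | intermediate
33 | hydroxy enal silyl ether (name in step 21) | OCCC[C@H]1/C(=C(/C)C=O)CC[C@](C)(O)[C@]1(C)CC/C=C(\C)[C@H](O[Si](C)(C)C(C)(C)C)C/C=C(\C)CCC=C(C)C | intermediate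
34 | linoleic acid ((9Z,12Z)-octadeca-9,12-dienoic acid) | CCCCC/C=C\C/C=C\CCCCCCCC(=O)O | starting material
35 | 5-O-tert-butyldimethylsilyl ether of the target | CCCCC/C=C\C/C=C\CCCCCCCC(=O)OCCC[C@H]1/C(=C(/C)C=O)CC[C@](C)(O)[C@]1(C)CC/C=C(\C)[C@H](O[Si](C)(C)C(C)(C)C)C/C=C(\C)CCC=C(C)C | intermediate
36 | 3-[(1S,2R,3S,6Z)-3-hydroxy-2-{(3E,5R,7E)-5-hydroxy-4,8,12-trimethyltrideca-3,7,11-trien-1-yl}-2,3-dimethyl-6-(1-oxopropan-2-ylidene)cyclohexyl]propyl (9Z,12Z)-octadeca-9,12-dienoate | CCCCC/C=C\C/C=C\CCCCCCCC(=O)OCCC[C@H]1/C(=C(/C)C=O)CC[C@](C)(O)[C@]1(C)CC/C=C(\C)[C@H](O)C/C=C(\C)CCC=C(C)C | target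

**Step count and risks**
Total: 23 steps. Longest linear sequence: 15 steps (1, 2, 5–13, 20–23).

Steps most likely to fail:

1. Step 10 (key step). The palladium homoenolate may undergo beta-hydride elimination (enone formation and reduction of the triflate) faster than ring-closing reductive elimination, or the alkenylpalladium may lose its geometry. The fallback sets out from 15 and returns at 17. The siloxycyclopropane of 15 is opened with N-iodosuccinimide (CH2Cl2, 0 °C) to the beta-iodo ketone methyl (2E,4R,5R)-5-(3-iodopropanoyl)-2,5-dimethyl-4-{3-[(2,2-dimethylpropanoyl)oxy]propyl}-3-{[(trifluoromethyl)sulfonyl]oxy}hepta-2,6-dienoate F1. Its primary iodide and enol triflate are then joined by nickel-catalysed reductive cross-electrophile coupling (NiBr2·glyme, 4,4'-di-tert-butyl-2,2'-bipyridine, Mn powder, DMA, rt), a radical-based closure that does not pass through a palladium homoenolate, to give 17.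

2. Step 12. Both faces of the exocyclic methylidene group are flanked by an axial substituent, so facial selectivity of the epoxidation may be poor or reversed, and the vinyl group may be epoxidised in part.

3. Step 7. Rearrangement at the hindered, fully substituted allyl terminus may be slow, with erosion of enantio- or diastereocontrol by the boron controller. The fallback sets out from 9 and returns at 11. LiN(iPr)2 and Me3SiCl (THF, −78 °C) give the E(O) trimethylsilyl ketene acetal of 9 F2, which rearranges on warming through the same chair to the racemic trimethylsilyl ester of the anti acid F3. Aqueous work-up gives the racemic (2R*,3R*)-acid F4, and preparative chromatography on a chiral stationary phase delivers 11.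

**Further compounds**
F1 | step 10 | methyl (2E,4R,5R)-5-(3-iodopropanoyl)-2,5-dimethyl-4-{3-[(2,2-dimethylpropanoyl)oxy]propyl}-3-{[(trifluoromethyl)sulfonyl]oxy}hepta-2,6-dienoate | CC(C)(C)C(=O)OCCC[C@@H](/C(OS(=O)(=O)C(F)(F)F)=C(/C)C(=O)OC)[C@@](C)(C=C)C(=O)CCI
F2 | step 7 | E(O) trimethylsilyl ketene acetal of 9 | CC(C)(C)C(=O)OCCC/C=C(\OC/C=C(\C)C1(O[Si](CC)(CC)CC)CC1)O[Si](C)(C)C
F3 | step 7 | racemic trimethylsilyl ester of the (2R*,3R*)-acid | CC(C)(C)C(=O)OCCC[C@@H](C(=O)O[Si](C)(C)C)[C@@](C)(C=C)C1(O[Si](CC)(CC)CC)CC1.CC(C)(C)C(=O)OCCC[C@H](C(=O)O[Si](C)(C)C)[C@](C)(C=C)C1(O[Si](CC)(CC)CC)CC1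
F4 | step 7 | racemic (2R*,3R*)-2-{3-[(2,2-dimethylpropanoyl)oxy]propyl}-3-methyl-3-{1-[(triethylsilyl)oxy]cyclopropyl}pent-4-enoic acid | CC(C)(C)C(=O)OCCC[C@@H](C(=O)O)[C@@](C)(C=C)C1(O[Si](CC)(CC)CC)CC1.CC(C)(C)C(=O)OCCC[C@H](C(=O)O)[C@](C)(C=C)C1(O[Si](CC)(CC)CC)CC1
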